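## Retrosynthetic overview

1. Target 26 ⇒ bicyclic aldehyde 23. One operation breaks C1–C7 and makes C6–C7, so the cyclopentane (ring B) expands to the ten-membered ring C. It frees the C1 ketone and sets C6 and C7.
2. 23 ⇒ bromide 20. An intramolecular Barbier closure of the bromomethylbutenolide onto its own ketone forms C1–C7 (ring B), followed by acetal hydrolysis.
3. 20 ⇒ 18. Ketohydroxylation of the C1=C10 alkene sets C10, and ring-closing metathesis makes C7=C11 (butenolide, ring A).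
4. 18 ⇒ 10 + 11 + 14 + 17. A syn-alkoxyallylboration makes C8–C9, and two esterifications follow.
5. 10 ⇒ 6 + 8 by B-alkyl Suzuki coupling (C1–C2), and 6 ⇒ 1 + 2 + 5 by anti-crotylboration (C4–C5). Ring order: A, then B, then C (from B).

Assumption: skeleton atoms carry germacrane locants (C1 ring ketone, C2/C3 CH2, C4 CHMe, C5 CH–O-isovaleryl, C6 CHOH, C7/C8 lactone fusion, C9 CH–O-methylbutanoyl, C10 C(OH)Me, C11–C13 methylene-lactone carbons); the Ipc reagents are taken to follow the usual closed-chair model; the C1 configuration drawn for 22–24 is the expected one and is erased in step 12.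

## Route

Step 1
Reactants: 1 (E)-but-2-ene; 2 2,2-dimethoxyacetaldehyde
Product: 4 (2R,3R)-1,1-dimethoxy-3-methylpent-4-en-2-ol, via crotylborane 3 (not isolated)
Conditions: 1, n-BuLi, KOt-Bu, THF, −78 to −45 °C; (+)-Ipc2BOMe [from (−)-α-pinene], −78 °C; BF3·OEt2; 2, −78 °C; NaOH, H2O2
Reagents that add atoms: none
Why: Brown asymmetric crotylboration, in which the (E)-crotylborane reacts through a closed chair so that C4/C5 come out anti, and the (−)-α-pinene-derived ligands direct attack to the Re face of 2 to give 4R,5R.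

Step 2
Reactants: 4 (2R,3R)-1,1-dimethoxy-3-methylpent-4-en-2-ol; 5 3-methylbutanoyl chloride
Product: 6 (2R,3R)-1,1-dimethoxy-3-methylpent-4-en-2-yl 3-methylbutanoate
Conditions: Et3N, DMAP (cat.), CH2Cl2, 0 °C to rt
Reagents that add atoms: none
Why: DMAP-catalysed O-acylation puts the isovalerate on O5 while it is the only hydroxyl in the molecule, so C5 and C6 never need to be told apart later and no stereocentre is touched.

Step 3
Reactants: 7 (E)-3-iodo-2-methylprop-2-en-1-ol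
Product: 8 (E)-3-iodo-2-methylprop-2-enal
Conditions: MnO2, CH2Cl2, rt
Reagents that add atoms: none
Why: Chemoselective MnO2 oxidation of an allylic alcohol gives the enal and keeps the (E)-vinyl iodide geometry.

Step 4
Reactants: 6 (2R,3R)-1,1-dimethoxy-3-methylpent-4-en-2-yl 3-methylbutanoate; 8 (E)-3-iodo-2-methylprop-2-enal
Product: 10 (2R,3R,6E)-1,1-dimethoxy-3,7-dimethyl-8-oxooct-6-en-2-yl 3-methylbutanoate, via alkyl-9-BBN adduct 9 (not isolated)
Conditions: 9-BBN, THF, rt; then 8, Pd(dppf)Cl2 (5 mol %), AsPh3, Cs2CO3, DMF/H2O, rt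
Reagents that add atoms: none
Why: Anti-Markovnikov hydroboration of the only alkene, then B-alkyl Suzuki–Miyaura coupling with retention of the vinyl iodide geometry, forms C1–C2 and the (E)-trisubstituted C1=C10 alkene.

Step 5
Reactants: 10 (2R,3R,6E)-1,1-dimethoxy-3,7-dimethyl-8-oxooct-6-en-2-yl 3-methylbutanoate; 11 3-(methoxymethoxy)prop-1-ene
Product: 13 (2R,3R,6E,8S,9S)-8-hydroxy-1,1-dimethoxy-9-(methoxymethoxy)-3,7-dimethylundeca-6,10-dien-2-yl 3-methylbutanoate, via alkoxyallylborane 12 (not isolated)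
Conditions: 11, s-BuLi, THF, −78 °C; (+)-Ipc2BOMe [from (−)-α-pinene]; BF3·OEt2; 10, −78 °C; NaBO3·4H2O, THF/H2O, rt
Reagents that add atoms: none
Why: Brown alkoxyallylboration, in which the (Z)-γ-alkoxyallylborane in a closed chair gives the syn C8/C9 pair, Re-face attack on the enal fixes the absolute sense, and the product leaves O9 free with O8 masked.

Step 6
Reactants: 13 (2R,3R,6E,8S,9S)-8-hydroxy-1,1-dimethoxy-9-(methoxymethoxy)-3,7-dimethylundeca-6,10-dien-2-yl 3-methylbutanoate; 14 (R)-2-methylbutanoic acid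
Product: 15 (2R,3R,6E,8S,9S)-1,1-dimethoxy-9-(methoxymethoxy)-3,7-dimethyl-8-{[(2R)-2-methylbutanoyl]oxy}undeca-6,10-dien-2-yl 3-methylbutanoate
Conditions: DCC, DMAP (cat.), CH2Cl2, 0 °C
Reagents that add atoms: none
Why: Steglich esterification of the single free hydroxyl (O9) brings in the side-chain stereocentre from enantiopure 14 without touching C9.

Step 7
Reactants: 15 (2R,3R,6E,8S,9S)-1,1-dimethoxy-9-(methoxymethoxy)-3,7-dimethyl-8-{[(2R)-2-methylbutanoyl]oxy}undeca-6,10-dien-2-yl 3-methylbutanoate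
Product: 16 (2R,3R,6E,8S,9S)-9-hydroxy-1,1-dimethoxy-3,7-dimethyl-8-{[(2R)-2-methylbutanoyl]oxy}undeca-6,10-dien-2-yl 3-methylbutanoate
Conditions: HCl (cat.), MeOH, 40 °C
Reagents that add atoms: none
Why: Acid-catalysed acetal exchange cleaves the MOM ether, the C6 dimethyl acetal only exchanges degenerately in methanol, and doing this before the C1 ketone exists stops O8 from being trapped as a cyclic ketal.

Step 8
Reactants: 16 (2R,3R,6E,8S,9S)-9-hydroxy-1,1-dimethoxy-3,7-dimethyl-8-{[(2R)-2-methylbutanoyl]oxy}undeca-6,10-dien-2-yl 3-methylbutanoate; 17 2-(bromomethyl)acrylic acid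
Product: 18 (2R,3R,6E,8S,9S)-9-{[2-(bromomethyl)acryloyl]oxy}-1,1-dimethoxy-3,7-dimethyl-8-{[(2R)-2-methylbutanoyl]oxy}undeca-6,10-dien-2-yl 3-methylbutanoate
Conditions: DCC, DMAP (5 mol %), CH2Cl2, −10 °C
Reagents that add atoms: none
Why: Steglich esterification of the only free hydroxyl (O8) with retention at C8 brings in C11, C12, C13 and the allylic bromide in one piece.

Step 9
Reactants: 18 (2R,3R,6E,8S,9S)-9-{[2-(bromomethyl)acryloyl]oxy}-1,1-dimethoxy-3,7-dimethyl-8-{[(2R)-2-methylbutanoyl]oxy}undeca-6,10-dien-2-yl 3-methylbutanoate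
Product: 19 (2R,3R,6E,8S)-8-[(2S)-4-(bromomethyl)-5-oxo-2,5-dihydrofuran-2-yl]-1,1-dimethoxy-3,7-dimethyl-8-{[(2R)-2-methylbutanoyl]oxy}oct-6-en-2-yl 3-methylbutanoate
Conditions: second-generation Hoveyda–Grubbs catalyst (5 mol %), toluene, 70 °C
Reagents that add atoms: none
Why: Ring-closing metathesis of the vinyl carbinol acrylate joins only the two terminal alkenes to give the 3-(bromomethyl)butenolide (ring A), and the trisubstituted C1=C10 alkene and all stereocentres stay untouched.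

Step 10
Reactants: 19 (2R,3R,6E,8S)-8-[(2S)-4-(bromomethyl)-5-oxo-2,5-dihydrofuran-2-yl]-1,1-dimethoxy-3,7-dimethyl-8-{[(2R)-2-methylbutanoyl]oxy}oct-6-en-2-yl 3-methylbutanoate
Product: 20 (2R,3R,7R,8R)-8-[(2S)-4-(bromomethyl)-5-oxo-2,5-dihydrofuran-2-yl]-7-hydroxy-1,1-dimethoxy-3,7-dimethyl-8-{[(2R)-2-methylbutanoyl]oxy}-6-oxooctan-2-yl 3-methylbutanoate
Conditions: RuCl3 (2 mol %), Oxone, NaHCO3, EtOAc/MeCN/H2O, rt, 15 min
Reagents that add atoms: potassium peroxymonosulfate (Oxone), [K+].[O-]S(=O)(=O)OO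
Why: RuO4-catalysed ketohydroxylation attacks only the electron-rich trisubstituted alkene under near-neutral conditions that the base-labile bromobutenolide tolerates, the regiochemistry is fixed because only C1 carries hydrogen, and addition anti to the bulky butenolide with the C9 acyloxy group inside (erythro outcome) gives 10R.

Step 11
Reactants: 20 (2R,3R,7R,8R)-8-[(2S)-4-(bromomethyl)-5-oxo-2,5-dihydrofuran-2-yl]-7-hydroxy-1,1-dimethoxy-3,7-dimethyl-8-{[(2R)-2-methylbutanoyl]oxy}-6-oxooctan-2-yl 3-methylbutanoate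
Product: 23 (3aR,4R,5R,6R,6aS)-4,5-dihydroxy-5-methyl-3-methylidene-4-{(3R,4R)-3-methyl-4-[(3-methylbutanoyl)oxy]-5-oxopentyl}-2-oxohexahydro-2H-cyclopenta[b]furan-6-yl (2R)-2-methylbutanoate, via allylzinc bromide 21 (not isolated), via bicyclic acetal 22 (not isolated)
Conditions: Zn dust, THF/sat. aq. NH4Cl, 0 °C; then 1 M HCl, rt
Reagents that add atoms: water, O
Why: Intramolecular Barbier allylation, in which the allylzinc attacks through C7 the ketone three atoms away (fast five-membered closure, cis ring fusion forced by the tether, C1–OH cis to C11 from the closed transition state); this stores the ketone and the allyl nucleophile together in ring B, so the acetal can then be hydrolysed with no 1,6-keto-aldehyde or allylic bromide present.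

Step 12
Reactants: 23 (3aR,4R,5R,6R,6aS)-4,5-dihydroxy-5-methyl-3-methylidene-4-{(3R,4R)-3-methyl-4-[(3-methylbutanoyl)oxy]-5-oxopentyl}-2-oxohexahydro-2H-cyclopenta[b]furan-6-yl (2R)-2-methylbutanoate
Product: 26 (3aR,4R,5R,6R,10R,11R,11aS)-4,10-dihydroxy-6,10-dimethyl-3-methylidene-5-[(3-methylbutanoyl)oxy]-2,9-dioxododecahydrocyclodeca[b]furan-11-yl (2R)-2-methylbutanoate, via bis(ethylzinc) alkoxide 24 (not isolated), via ring-opened allylzinc 25 (not isolated)
Conditions: Et2Zn (2.2 equiv), THF (1 mM), 0 to 40 °C; sat. aq. NH4Cl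
Reagents that add atoms: none
Why: Proposed new method: ring expansion from five to ten members by allyl transfer, in which Et2Zn converts the diol into zinc alkoxide 24, the crowded and strained homoallylic C1 alkoxide undergoes heterolytic C1–C7 cleavage (retro-Barbier, β-carbon elimination) to regenerate the C1 ketone and the allylzinc 25, re-addition to the hindered ketone is reversible whereas SE2' addition of C7 to the more electrophilic C6 aldehyde gives a secondary alkoxide irreversibly so that ring B is funnelled into ring C, C7 is attacked anti to the C9 chain on C8 (trans lactone) and the ring-locked (E)-allylzinc in a chair gives the anti C6/C7 pair (6R,7R) with O6 left free next to the isovalerate already on O5; the closest known reaction type is the fragmentation of hindered tertiary homoallylic zinc alkoxides used as masked allylzinc reagents for intermolecular aldehyde allylation, which has not been used within one molecule to enlarge a ring.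

## Compound list

1 | (E)-but-2-ene | C/C=C/C | starting material
2 | 2,2-dimethoxyacetaldehyde | COC(OC)C=O | starting material
3 | (E)-crotylbis(isopinocampheyl)borane, Ipc groups from (−)-α-pinene | C/C=C/CB([C@H]1C[C@H]2C[C@@H]([C@@H]1C)C2(C)C)[C@H]1C[C@H]2C[C@@H]([C@@H]1C)C2(C)C | intermediate
4 | (2R,3R)-1,1-dimethoxy-3-methylpent-4-en-2-ol | COC(OC)[C@H](O)[C@H](C)C=C | intermediate
5 | 3-methylbutanoyl chloride (isovaleryl chloride) | CC(C)CC(=O)Cl | starting material
6 | (2R,3R)-1,1-dimethoxy-3-methylpent-4-en-2-yl 3-methylbutanoate | COC(OC)[C@H](OC(=O)CC(C)C)[C@H](C)C=C | intermediate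
7 | (E)-3-iodo-2-methylprop-2-en-1-ol | OC/C(C)=C/I | starting material
8 | (E)-3-iodo-2-methylprop-2-enal | O=C/C(C)=C/I | intermediate
9 | (2R,3R)-5-(9-borabicyclo[3.3.1]nonan-9-yl)-1,1-dimethoxy-3-methylpentan-2-yl 3-methylbutanoate | COC(OC)[C@H](OC(=O)CC(C)C)[C@H](C)CCB1C2CCCC1CCC2 | intermediate
10 | (2R,3R,6E)-1,1-dimethoxy-3,7-dimethyl-8-oxooct-6-en-2-yl 3-methylbutanoate | COC(OC)[C@H](OC(=O)CC(C)C)[C@H](C)CC/C=C(C)/C=O | intermediate
11 | 3-(methoxymethoxy)prop-1-ene (allyl MOM ether) | C=CCOCOC | starting material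
12 | [(Z)-3-(methoxymethoxy)allyl]bis(isopinocampheyl)borane, Ipc groups from (−)-α-pinene | COCO/C=C\CB([C@H]1C[C@H]2C[C@@H]([C@@H]1C)C2(C)C)[C@H]1C[C@H]2C[C@@H]([C@@H]1C)C2(C)C | intermediate
13 | (2R,3R,6E,8S,9S)-8-hydroxy-1,1-dimethoxy-9-(methoxymethoxy)-3,7-dimethylundeca-6,10-dien-2-yl 3-methylbutanoate | COC(OC)[C@H](OC(=O)CC(C)C)[C@H](C)CC/C=C(C)/[C@H](O)[C@@H](OCOC)C=C | intermediate
14 | (R)-2-methylbutanoic acid | CC[C@@H](C)C(=O)O | starting material
15 | (2R,3R,6E,8S,9S)-1,1-dimethoxy-9-(methoxymethoxy)-3,7-dimethyl-8-{[(2R)-2-methylbutanoyl]oxy}undeca-6,10-dien-2-yl 3-methylbutanoate | COC(OC)[C@H](OC(=O)CC(C)C)[C@H](C)CC/C=C(C)/[C@H](OC(=O)[C@H](C)CC)[C@@H](OCOC)C=C | intermediate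
16 | (2R,3R,6E,8S,9S)-9-hydroxy-1,1-dimethoxy-3,7-dimethyl-8-{[(2R)-2-methylbutanoyl]oxy}undeca-6,10-dien-2-yl 3-methylbutanoate | COC(OC)[C@H](OC(=O)CC(C)C)[C@H](C)CC/C=C(C)/[C@H](OC(=O)[C@H](C)CC)[C@@H](O)C=C | intermediate
17 | 2-(bromomethyl)acrylic acid | C=C(CBr)C(=O)O | starting material
18 | (2R,3R,6E,8S,9S)-9-{[2-(bromomethyl)acryloyl]oxy}-1,1-dimethoxy-3,7-dimethyl-8-{[(2R)-2-methylbutanoyl]oxy}undeca-6,10-dien-2-yl 3-methylbutanoate | COC(OC)[C@H](OC(=O)CC(C)C)[C@H](C)CC/C=C(C)/[C@H](OC(=O)[C@H](C)CC)[C@@H](OC(=O)C(=C)CBr)C=C | intermediate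
19 | (2R,3R,6E,8S)-8-[(2S)-4-(bromomethyl)-5-oxo-2,5-dihydrofuran-2-yl]-1,1-dimethoxy-3,7-dimethyl-8-{[(2R)-2-methylbutanoyl]oxy}oct-6-en-2-yl 3-methylbutanoate | COC(OC)[C@H](OC(=O)CC(C)C)[C@H](C)CC/C=C(C)/[C@H](OC(=O)[C@H](C)CC)[C@H]1OC(=O)C(CBr)=C1 | intermediate
20 | (2R,3R,7R,8R)-8-[(2S)-4-(bromomethyl)-5-oxo-2,5-dihydrofuran-2-yl]-7-hydroxy-1,1-dimethoxy-3,7-dimethyl-8-{[(2R)-2-methylbutanoyl]oxy}-6-oxooctan-2-yl 3-methylbutanoate | COC(OC)[C@H](OC(=O)CC(C)C)[C@H](C)CCC(=O)[C@](C)(O)[C@H](OC(=O)[C@H](C)CC)[C@H]1OC(=O)C(CBr)=C1 | intermediate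
21 | allylzinc bromide formed from 20 (CH2ZnBr in place of CH2Br) | COC(OC)[C@H](OC(=O)CC(C)C)[C@H](C)CCC(=O)[C@](C)(O)[C@H](OC(=O)[C@H](C)CC)[C@H]1OC(=O)C(C[Zn]Br)=C1 | intermediate
22 | (3aR,4R,5R,6R,6aS)-4-{(3R,4R)-5,5-dimethoxy-3-methyl-4-[(3-methylbutanoyl)oxy]pentyl}-4,5-dihydroxy-5-methyl-3-methylidene-2-oxohexahydro-2H-cyclopenta[b]furan-6-yl (2R)-2-methylbutanoate | C=C1C(=O)O[C@H]2[C@@H]1[C@](O)(CC[C@@H](C)[C@@H](OC(=O)CC(C)C)C(OC)OC)[C@](C)(O)[C@@H]2OC(=O)[C@H](C)CC | intermediate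
23 | (3aR,4R,5R,6R,6aS)-4,5-dihydroxy-5-methyl-3-methylidene-4-{(3R,4R)-3-methyl-4-[(3-methylbutanoyl)oxy]-5-oxopentyl}-2-oxohexahydro-2H-cyclopenta[b]furan-6-yl (2R)-2-methylbutanoate | C=C1C(=O)O[C@H]2[C@@H]1[C@](O)(CC[C@@H](C)[C@@H](OC(=O)CC(C)C)C=O)[C@](C)(O)[C@@H]2OC(=O)[C@H](C)CC | intermediate
24 | bis(ethylzinc) alkoxide of 23 (O1 and O10 metalated) | C=C1C(=O)O[C@H]2[C@@H]1[C@](O[Zn]CC)(CC[C@@H](C)[C@@H](OC(=O)CC(C)C)C=O)[C@](C)(O[Zn]CC)[C@@H]2OC(=O)[C@H](C)CC | intermediate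
25 | ring-opened keto aldehyde carrying the (butenolid-3-yl)methyl(ethyl)zinc unit and the O10 ethylzinc alkoxide | O=C[C@H](OC(=O)CC(C)C)[C@H](C)CCC(=O)[C@](C)(O[Zn]CC)[C@H](OC(=O)[C@H](C)CC)[C@H]1OC(=O)C(C[Zn]CC)=C1 | intermediate
26 | (3aR,4R,5R,6R,10R,11R,11aS)-4,10-dihydroxy-6,10-dimethyl-3-methylidene-5-[(3-methylbutanoyl)oxy]-2,9-dioxododecahydrocyclodeca[b]furan-11-yl (2R)-2-methylbutanoate (CNP0269576.1) | C=C1C(=O)O[C@H]2[C@H]1[C@@H](O)[C@H](OC(=O)CC(C)C)[C@H](C)CCC(=O)[C@](C)(O)[C@@H]2OC(=O)[C@H](C)CC | target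

## Step count and risk

Total step count: 12. Longest linear sequence: 11 (steps 1, 2 and 4–12; step 3 is a one-step branch).

**Step 12 (the proposed ring expansion).**
- The C1–C7 cleavage may be too slow below the temperature at which Et2Zn ethylates the activated aldehyde.
- The zinc alkoxide formed at O6 can cause an O5-to-O6 acyl shift or translactonisation.
- The transient butenolide 25 can lose the C9 acyloxy group.
- The 1,2-syn C5/C6 relationship is the anti-Felkin one, so control rests on the nucleophile alone.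
- Fallback with known chemistry: it sets out from 20 and comes back at 26. The dimethyl acetal of 20 is hydrolysed (aq. TFA, CH2Cl2, 0 °C) to the open-chain bromo keto aldehyde F1. F1 is then closed directly by a Nozaki–Hiyama–Kishi-type allylation (CrCl2, THF, syringe-pump addition). Allylchromium reagents strongly prefer aldehydes to hindered ketones, and this closure is established for ten-membered germacranolide rings.

**Step 10 (ketohydroxylation).**
- The C10 configuration rests on substrate control by an allylic ester.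
- Over-oxidation to C–C cleavage products is possible.
- Oxone may attack the acetal.
- Fallback: it sets out from 19 and comes back at 20. A reagent-controlled dihydroxylation uses stoichiometric OsO4 and (DHQD)2PHAL in toluene at −78 °C, under neutral conditions with NaHSO3 work-up. By the mnemonic this is top-face attack, matched with the substrate bias, and it gives the diol F2. Dess–Martin periodinane then oxidises the only secondary carbinol (C1) of F2 to 20.

**Step 9 (ring-closing metathesis).**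
- The 1,1-disubstituted, electron-poor acrylate closes slowly.
- The reactive allylic bromide may shorten the catalyst lifetime.
- Fallback: it sets out from 16 and comes back at 19, and the halide is carried in masked form. Alcohol 16 is esterified with 2-{[(tert-butyldimethylsilyl)oxy]methyl}acrylic acid (DCC, DMAP) to give the silyloxymethyl acrylate F3. Metathesis of F3 gives the silyloxymethyl butenolide F4. Ph3PBr2 in CH2Cl2 then converts the allylic silyl ether of F4 directly into the bromide 19.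

## Further compounds

F1 | step 12 | (2R,3R,7R,8R)-8-[(2S)-4-(bromomethyl)-5-oxo-2,5-dihydrofuran-2-yl]-7-hydroxy-3,7-dimethyl-8-{[(2R)-2-methylbutanoyl]oxy}-1,6-dioxooctan-2-yl 3-methylbutanoate | O=C[C@H](OC(=O)CC(C)C)[C@H](C)CCC(=O)[C@](C)(O)[C@H](OC(=O)[C@H](C)CC)[C@H]1OC(=O)C(CBr)=C1
F2 | step 10 | (2R,3R,6R,7S,8R)-8-[(2S)-4-(bromomethyl)-5-oxo-2,5-dihydrofuran-2-yl]-6,7-dihydroxy-1,1-dimethoxy-3,7-dimethyl-8-{[(2R)-2-methylbutanoyl]oxy}octan-2-yl 3-methylbutanoate | COC(OC)[C@H](OC(=O)CC(C)C)[C@H](C)CC[C@@H](O)[C@](C)(O)[C@H](OC(=O)[C@H](C)CC)[C@H]1OC(=O)C(CBr)=C1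
F3 | step 9 | (2R,3R,6E,8S,9S)-9-{[2-({[tert-butyl(dimethyl)silyl]oxy}methyl)acryloyl]oxy}-1,1-dimethoxy-3,7-dimethyl-8-{[(2R)-2-methylbutanoyl]oxy}undeca-6,10-dien-2-yl 3-methylbutanoate | COC(OC)[C@H](OC(=O)CC(C)C)[C@H](C)CC/C=C(C)/[C@H](OC(=O)[C@H](C)CC)[C@@H](OC(=O)C(=C)CO[Si](C)(C)C(C)(C)C)C=C
F4 | step 9 | (2R,3R,6E,8S)-8-[(2S)-4-({[tert-butyl(dimethyl)silyl]oxy}methyl)-5-oxo-2,5-dihydrofuran-2-yl]-1,1-dimethoxy-3,7-dimethyl-8-{[(2R)-2-methylbutanoyl]oxy}oct-6-en-2-yl 3-methylbutanoate | COC(OC)[C@H](OC(=O)CC(C)C)[C@H](C)CC/C=C(C)/[C@H](OC(=O)[C@H](C)CC)[C@H]1OC(=O)C(CO[Si](C)(C)C(C)(C)C)=C1
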